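The depside is cut at its ester C(=O)–O bond into a ring A acid and a ring B phenol. In ring B (the benzoic acid ring) heptyl on C6, carboxyl on C1 and methoxy on C2 sit on three adjacent carbons; the key step exploits this by placing an aryne triple bond across C1–C6 with the C2 methoxy oxygen beside it. In one flask heptylmagnesium bromide adds at C6 and CO2 is captured at C1, so the flanked carboxyl group is introduced directly. The aryne precursor is 1-fluoro-3-methoxy-5-(triisopropylsilyloxy)benzene, lithiated between fluorine and methoxy. Ring A comes from 5-heptylresorcinol by formylation, selective methylation, benzylation and oxidation.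

Key step: step 2

Remark: heptylmagnesium bromide (3) is taken as a purchased, titrated solution in diethyl ether; the target has no stereocenter, so no configuration has to be set.

Step 1
Reactants: 1 3-fluoro-5-methoxyphenol
Product: 2 1-fluoro-3-methoxy-5-(triisopropylsilyloxy)benzene
Conditions: i-Pr3SiCl, imidazole, DMF, rt
Reagents that add atoms: triisopropylsilyl chloride, CC(C)[Si](Cl)(C(C)C)C(C)C
Why: Imidazole-promoted O-silylation of the only hydroxyl is routine for phenols and installs a bulky, base-stable ether that later keeps the organolithium away from the two ring positions next to it.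

Step 2
Reactants: 2 1-fluoro-3-methoxy-5-(triisopropylsilyloxy)benzene; 3 heptylmagnesium bromide
Product: 7 2-heptyl-6-methoxy-4-(triisopropylsilyloxy)benzoic acid, via aryllithium 4 (not isolated), via aryne 5 (not isolated), via arylmagnesium bromide 6 (not isolated)
Conditions: n-BuLi (1.05 equiv), THF, −78 °C; 3 (2.5 equiv, Et2O), −78 °C → rt; CO2 (dry gas), 0 °C → rt; 1 M HCl, 0 °C
Reagents that add atoms: carbon dioxide, O=C=O
Why: n-BuLi should deprotonate 2 at the one ring carbon flanked by both the acidifying fluorine and the coordinating methoxy oxygen, giving aryllithium 4, because the bulky triisopropylsilyloxy group is a poor director and shields its two neighbouring protons. On warming in the presence of the Grignard reagent, 4 loses LiF to give aryne 5, whose triple bond is polarised by the inductive pull of the adjacent methoxy oxygen, so the heptyl nucleophile attacks the aryne carbon remote from methoxy and magnesium ends on the carbon beside it (6). The small electrophile CO2 then carboxylates this di-ortho-substituted arylmagnesium and acidic work-up should deliver 7; the aryl–heptyl and aryl–carboxyl bonds are formed, no ring is closed and no stereocenter is created. The closest known reaction type is the three-component aryne coupling of ortho-lithiated fluoroanisoles with Grignard reagents followed by electrophilic quench. The step needs site-selective lithiation and regioselective Grignard addition, secured by the fluorine/methoxy pair and by the methoxy group next to the triple bond respectively.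

Step 3
Reactants: 7 2-heptyl-6-methoxy-4-(triisopropylsilyloxy)benzoic acid
Product: 8 benzyl 2-heptyl-6-methoxy-4-(triisopropylsilyloxy)benzoate
Conditions: BnBr, KHCO3, DMF, rt
Reagents that add atoms: benzyl bromide, BrCc1ccccc1
Why: Carboxylate O-alkylation (SN2 at the benzylic carbon) needs no attack at the shielded carbonyl carbon, so the di-ortho-substituted acid should esterify readily, and the weak base KHCO3 leaves the aryl silyl ether intact.

Step 4
Reactants: 8 benzyl 2-heptyl-6-methoxy-4-(triisopropylsilyloxy)benzoate
Product: 9 benzyl 2-heptyl-4-hydroxy-6-methoxybenzoate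
Conditions: Bu4NF, AcOH, THF, 0 °C
Reagents that add atoms: none
Why: Fluoride-induced desilylation of an aryl silyl ether is fast at 0 °C, and the acetic acid buffer protonates the liberated phenoxide so that the benzyl ester is not endangered.

Step 5
Reactants: 10 5-heptylresorcinol
Product: 12 2,4-dihydroxy-6-heptylbenzaldehyde, via iminium chloride 11 (not isolated)
Conditions: POCl3, DMF, 0 °C → rt; then H2O, 50 °C
Reagents that add atoms: N,N-dimethylformamide, CN(C)C=O (formyl carbon); water, O (formyl oxygen)
Why: Vilsmeier–Haack formylation of the electron-rich resorcinol should occur at the ring carbon ortho to one hydroxyl and para to the other (two equivalent sites by symmetry) in preference to the crowded carbon between the hydroxyls, and hydrolysis of iminium 11 frees the aldehyde.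

Step 6
Reactants: 12 2,4-dihydroxy-6-heptylbenzaldehyde
Product: 13 2-heptyl-6-hydroxy-4-methoxybenzaldehyde
Conditions: MeI (1.05 equiv), K2CO3 (1.0 equiv), acetone, rt → 40 °C
Reagents that add atoms: iodomethane, CI
Why: Williamson etherification with one equivalent of base should be selective for the para hydroxyl, because the ortho hydroxyl is hydrogen-bonded to the formyl oxygen and is therefore less acidic and less nucleophilic.

Step 7
Reactants: 13 2-heptyl-6-hydroxy-4-methoxybenzaldehyde
Product: 14 2-(benzyloxy)-6-heptyl-4-methoxybenzaldehyde
Conditions: BnBr, K2CO3, DMF, 60 °C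
Reagents that add atoms: benzyl bromide, BrCc1ccccc1
Why: Williamson benzylation under more forcing conditions alkylates the remaining chelated phenol, masking it so that it cannot compete as a nucleophile in the ester-forming step.

Step 8
Reactants: 14 2-(benzyloxy)-6-heptyl-4-methoxybenzaldehyde
Product: 15 2-(benzyloxy)-6-heptyl-4-methoxybenzoic acid
Conditions: NaClO2, NaH2PO4, 2-methyl-2-butene, t-BuOH/H2O, rt
Reagents that add atoms: sodium chlorite, [Na+].[O-]Cl=O
Why: Pinnick oxidation converts the hindered, electron-rich aldehyde into the acid under buffered conditions, with 2-methyl-2-butene scavenging hypochlorous acid so that the ring is not chlorinated.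

Step 9
Reactants: 15 2-(benzyloxy)-6-heptyl-4-methoxybenzoic acid; 9 benzyl 2-heptyl-4-hydroxy-6-methoxybenzoate
Product: 17 benzyl 4-{[2-(benzyloxy)-6-heptyl-4-methoxybenzoyl]oxy}-2-heptyl-6-methoxybenzoate, via acid chloride 16 (not isolated)
Conditions: (COCl)2, DMF (cat.), CH2Cl2, 0 °C → rt, concentrate; then 9, Et3N, 4-(dimethylamino)pyridine (DMAP), CH2Cl2, 0 °C → rt
Reagents that add atoms: none
Why: Acyl chloride formation followed by DMAP-catalysed acylation is the standard esterification of a di-ortho-substituted benzoic acid, and the phenol of 9 is the only nucleophile present because its carboxyl is a benzyl ester and the ring A hydroxyl is a benzyl ether.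

Step 10
Reactants: 17 benzyl 4-{[2-(benzyloxy)-6-heptyl-4-methoxybenzoyl]oxy}-2-heptyl-6-methoxybenzoate
Product: 18 2-heptyl-4-[(2-heptyl-6-hydroxy-4-methoxybenzoyl)oxy]-6-methoxybenzoic acid (CNP0128141.0)
Conditions: H2 (1 atm), 10% Pd/C, EtOAc, rt
Reagents that add atoms: none
Why: Catalytic hydrogenolysis should cleave the benzylic C–O bonds of both the benzyl ether and the benzyl ester while the aryl ester (depside) linkage, the methyl ethers and the rings stay untouched.

Compound list
1 | 3-fluoro-5-methoxyphenol | COc1cc(O)cc(F)c1 | starting material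
2 | 1-fluoro-3-methoxy-5-(triisopropylsilyloxy)benzene | COc1cc(F)cc(O[Si](C(C)C)(C(C)C)C(C)C)c1 | intermediate
3 | heptylmagnesium bromide | CCCCCCC[Mg]Br | starting material
4 | 2-fluoro-6-methoxy-4-(triisopropylsilyloxy)phenyllithium | COc1cc(O[Si](C(C)C)(C(C)C)C(C)C)cc(F)c1[Li] | intermediate
5 | 3-methoxy-5-(triisopropylsilyloxy)benzyne | COC1=CC(O[Si](C(C)C)(C(C)C)C(C)C)=CC#C1 | intermediate
6 | 2-heptyl-6-methoxy-4-(triisopropylsilyloxy)phenylmagnesium bromide | CCCCCCCc1cc(O[Si](C(C)C)(C(C)C)C(C)C)cc(OC)c1[Mg]Br | intermediate
7 | 2-heptyl-6-methoxy-4-(triisopropylsilyloxy)benzoic acid | CCCCCCCc1cc(O[Si](C(C)C)(C(C)C)C(C)C)cc(OC)c1C(=O)O | intermediate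
8 | benzyl 2-heptyl-6-methoxy-4-(triisopropylsilyloxy)benzoate | CCCCCCCc1cc(O[Si](C(C)C)(C(C)C)C(C)C)cc(OC)c1C(=O)OCc1ccccc1 | intermediate
9 | benzyl 2-heptyl-4-hydroxy-6-methoxybenzoate | CCCCCCCc1cc(O)cc(OC)c1C(=O)OCc1ccccc1 | intermediate
10 | 5-heptylresorcinol | CCCCCCCc1cc(O)cc(O)c1 | starting material
11 | (2,4-dihydroxy-6-heptylbenzylidene)dimethyliminium chloride | CCCCCCCc1cc(O)cc(O)c1C=[N+](C)C.[Cl-] | intermediate
12 | 2,4-dihydroxy-6-heptylbenzaldehyde | CCCCCCCc1cc(O)cc(O)c1C=O | intermediate
13 | 2-heptyl-6-hydroxy-4-methoxybenzaldehyde | CCCCCCCc1cc(OC)cc(O)c1C=O | intermediate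
14 | 2-(benzyloxy)-6-heptyl-4-methoxybenzaldehyde | CCCCCCCc1cc(OC)cc(OCc2ccccc2)c1C=O | intermediate
15 | 2-(benzyloxy)-6-heptyl-4-methoxybenzoic acid | CCCCCCCc1cc(OC)cc(OCc2ccccc2)c1C(=O)O | intermediate
16 | 2-(benzyloxy)-6-heptyl-4-methoxybenzoyl chloride | CCCCCCCc1cc(OC)cc(OCc2ccccc2)c1C(=O)Cl | intermediate
17 | benzyl 4-{[2-(benzyloxy)-6-heptyl-4-methoxybenzoyl]oxy}-2-heptyl-6-methoxybenzoate | CCCCCCCc1cc(OC)cc(OCc2ccccc2)c1C(=O)Oc1cc(CCCCCCC)c(C(=O)OCc2ccccc2)c(OC)c1 | intermediate
18 | 2-heptyl-4-[(2-heptyl-6-hydroxy-4-methoxybenzoyl)oxy]-6-methoxybenzoic acid | CCCCCCCc1cc(OC)cc(O)c1C(=O)Oc1cc(CCCCCCC)c(C(=O)O)c(OC)c1 | target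

Total step count: 10. Longest linear sequence: 6 steps (steps 1, 2, 3, 4, 9, 10; the ring A branch, steps 5, 6, 7, 8, 9, 10, is equally long).

Steps most likely to fail

Step 2 (aryne coupling). What may go wrong is lithiation beside the silyloxy group instead of between fluorine and methoxy. The aryllithium may also lose LiF too early, so that butyl or a second aryllithium captures the aryne, and the Grignard addition may be incompletely regiocontrolled. The fallback avoids the aryne altogether; it sets out from compound 12 and comes back to the route at compound 7. The unchelated para hydroxyl of 12 is silylated selectively (i-Pr3SiCl, imidazole, CH2Cl2, 0 °C) to give 2-heptyl-6-hydroxy-4-(triisopropylsilyloxy)benzaldehyde F1. The remaining chelated hydroxyl is methylated under neutral Mitsunobu conditions (MeOH, PPh3, diisopropyl azodicarboxylate, THF), which spare the silyl ether, to give 2-heptyl-6-methoxy-4-(triisopropylsilyloxy)benzaldehyde F2. Pinnick oxidation (NaClO2, NaH2PO4, 2-methyl-2-butene) should then give 7.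

Step 9 (depside ester formation). What may go wrong is sluggish attack of the phenol at the shielded acyl carbon, so that hydrolysis of the acyl chloride competes, or loss of the ortho benzyl ether under the acidic conditions of chloride formation. The fallback uses the unprotected salicylic acid and a mixed-anhydride condensation; it sets out from compound 13 and comes back at compound 18. Pinnick oxidation of 13 gives 2-heptyl-6-hydroxy-4-methoxybenzoic acid F3. This is condensed with phenol 9 through its mixed trifluoroacetic anhydride (trifluoroacetic anhydride, toluene, rt), the hydrogen-bonded ortho hydroxyl needing no protection and any trifluoroacetate formed there being lost on aqueous work-up. The product is benzyl 2-heptyl-4-[(2-heptyl-6-hydroxy-4-methoxybenzoyl)oxy]-6-methoxybenzoate F4. Hydrogenolysis (H2, 10% Pd/C, EtOAc) removes the single benzyl group and should give 18.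

Step 5 (formylation). What may go wrong is formylation at the carbon between the two hydroxyls or double formylation, followed in step 6 by incomplete discrimination of the two hydroxyls. The fallback reverses the order and uses a chelation-directed formylation; it sets out from compound 10 and comes back at compound 13. Compound 10 is mono-methylated (MeI, one equivalent, K2CO3, acetone, with chromatographic separation from unreacted 10 and the dimethyl ether) to give 3-heptyl-5-methoxyphenol F5. Magnesium-mediated ortho-formylation (MgCl2, Et3N, paraformaldehyde, MeCN, reflux) delivers the formyl group only ortho to the free hydroxyl through the magnesium phenoxide, and preferentially para to methoxy, which should give 13 directly.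

Further compounds
F1 | step 2 | 2-heptyl-6-hydroxy-4-(triisopropylsilyloxy)benzaldehyde | CCCCCCCc1cc(O[Si](C(C)C)(C(C)C)C(C)C)cc(O)c1C=O
F2 | step 2 | 2-heptyl-6-methoxy-4-(triisopropylsilyloxy)benzaldehyde | CCCCCCCc1cc(O[Si](C(C)C)(C(C)C)C(C)C)cc(OC)c1C=O
F3 | step 9 | 2-heptyl-6-hydroxy-4-methoxybenzoic acid | CCCCCCCc1cc(OC)cc(O)c1C(=O)O
F4 | step 9 | benzyl 2-heptyl-4-[(2-heptyl-6-hydroxy-4-methoxybenzoyl)oxy]-6-methoxybenzoate | CCCCCCCc1cc(OC)cc(O)c1C(=O)Oc1cc(CCCCCCC)c(C(=O)OCc2ccccc2)c(OC)c1
F5 | step 5 | 3-heptyl-5-methoxyphenol | CCCCCCCc1cc(O)cc(OC)c1
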